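The easy step is to count what the gas can carry across, and to keep that count as the fraction of G left, not the fraction of E made.

G 0.054 M; J 11 mM (held); Q 0.54 mM; time 4.0 min

    E → D (k1 = 4.78 × 10⁻⁴ s⁻¹)
    J ⇌ L, rate k2*(csat - [L]) (k2 = 0.0191 s⁻¹, csat = 11 mM)
    G + L + Q → Q + E (k3 = 25600 M⁻² s⁻¹)
    L → Z (k4 = 0.00270 s⁻¹)
    G + L → G.L (k5 = 0.0154 M⁻¹ s⁻¹)

- at the start none of L is dissolved
- run time (flask): 4.0 min

- how much E there is at 4.0 min, in percent of the G charged
- concentration of L in solution at 4.0 min, in percent of saturation

Each E costs one L, so I name the supply time, the time that transfer into an empty solution needs to bring one L for each G charged: 4.28 min. The catalyst removes L with a pseudo-first-order constant of 0.746 s⁻¹ at full [G], far faster than the transfer coefficient of 0.0191 s⁻¹, so while [G] stays near its charge transfer is the rate-limiting step, and with [L] taken as zero the fraction of G left is one minus time over supply time, which gives a floor of 6.62% at 4.0 min. E formed evenly has a mean age of 2.00 min, and decay over that age keeps about 94.4% of it, so the upper end of my bracket for E is about 88.2%.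

But [L] is not zero. Taking it as steady and integrating, the fraction left becomes that floor plus a width times the logarithm of its own inverse, the width being the first-order exits of L over its catalytic removal, 2.92%. Putting the floor into the logarithm gives about 14.6% of G left. Letting E decay for the whole run then gives a lower end of 76.2%, and with the mean age I commit to 80.7%, with [L] at 14.6% of saturation.

The forecast, at 80.5% (76% to 84%) and 13% (11% to 15%), holds that “gas transfer limits the rate”, and its yield lies inside my bracket. The simulation gives 80.3% and 13.0%, with 15% of G left, and that yield stands inside the bracket as well.

In this flask at 1.96 min the half-life of L in the catalysed step is 1.6 s, much shorter than the 1.8 min of G in that step. The half-life of E by decay then is 24 min, longer than the run. Read at 1.0 min instead, the same charge has by the supply time a floor of 76.6% of its G left; the simulation of that reading gives 78% of G and 21.7% of E.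

The constants are assumed; the flask was simulated.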